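The earlier runs and the new flask stem from a simulated flask from invented constants, and the scatter is random.

Starting material lost turns up as target, idle complex counted in target, so y, the target with its idle complex in percent of the charge, is 100 minus the percent of starting material still left, and that rest is the thing you reckon.

in all of them: gas phase 0.19 mM (held); free catalyst 1.5 mol%

| flask | starting material | remark | time |
|---|---|---|---|
| teal | 1.4 mM | run made earlier |  |
| ochre | 2.2 mM | run made earlier |  |
| flask | 1.0 mM |  | 2.5 min |

- teal (time / min: target / %, idle complex / %): 0.167: 29.3, 0; 0.500: 61.1, 1.0; 0.833: 77.4, 1.0; 1.33: 91.3, 0.2; 2.00: 97.6, 1.9; 2.50: 99.0, 0.2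
- ochre (time / min: target / %, idle complex / %): 0.417: 59.4, 0.5; 0.833: 82.4, 0.1; 1.33: 94.2, 0; 1.50: 95.3, 2.3; 2.00: 99.3, 0.9; 2.50: 98.2, 1.8

(each reading ± 1 percentage point)

- target and idle complex together at 2.5 min, in percent of the starting material charged
- concentration of dissolved gas in solution at 2.5 min, in percent of saturation

- amounts and yields of target count idle complex too
- the earlier runs were read with a standard deviation of 1 percentage point
- at the start none of the gas phase is in solution

Let the clearing constant k (a pseudo-first-order constant) be the logarithm of charge over rest, divided by time. The teal reading at 1.33 min gives the clearing constant 1.84 min⁻¹, and the ochre reading at 0.833 min gives 2.09 min⁻¹. So from teal to ochre the charge, and the catalyst with it, grew by a factor of 1.57, while k, as read from these two scattered readings, grew by a factor of 1.14.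

Two extreme flasks can be done in the head. Suppose k ignores the charge: this flask keeps 1.84 min⁻¹, and its rest at 2.5 min is 1.02%. Suppose k follows the catalyst concentration: it falls to 1.31 min⁻¹, and the rest is 3.77%. You place this flask between them, because k as read rose from teal to ochre, but by less than the charge did. So you commit to y between 96.2% and 99.0%. The runs hold no reading of the gas, so you put no number on the dissolved gas.

The forecast gives y as 98.5% and the dissolved gas as 96% of saturation, holding that “k rises only weakly, roughly as concentration^0.3”. Its y lies inside your band.

The flask gives y as 96.5% and the dissolved gas as 84.2% of saturation, so the forecast's y stands within the tolerance and its figure for the gas is 12 percentage points too high. At 2.50 min the flask also holds 4.16 mM of decomposed reagent.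

    gas phase ⇌ dissolved gas, rate k1*(csat - [dissolved gas]) (kL = 0.980 s⁻¹)
    starting material + dissolved gas + free catalyst → free catalyst + target (k = 1.40 × 10⁷ M⁻² s⁻¹)
    free catalyst → spent catalyst (k = 4.80 × 10⁻⁴ s⁻¹)
    free catalyst + target ⇌ idle complex (K = 580 M⁻¹, k = 250 M⁻¹ s⁻¹)
    dissolved gas → decomposed reagent (k = 0.180 s⁻¹)

The flask's rest is 3.5%, inside your band and under the 3.77% of the catalyst-following end. Now take the same flask read at 40 s. There 1.31 min⁻¹ leaves 41.8% and 1.84 min⁻¹ leaves 29.3%. That neighbour flask kept 37% of its starting material, and its y was 63.3%.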